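**Plan**

1. Target numbering: ring C1–C6 (C1 carbinol, C3 CHCl, C4 CBr(CH3)), side chain C1′–C7′ (C2′ on C1, C5′ carbinol). Cuts: C2′–C3′ (sp2–sp3 coupling of a ring enol triflate with a side-chain alkylzinc), then C3–Cl and C4–Br (anti addition to a C3=C4 alkene), then the enol triflate back to a methyl ketone.
2. What remains, 1-acetyl-4-methylcyclohex-3-en-1-ol, is an α-ketol: the tertiary ring carbinol C1 carries the exocyclic carbonyl carbon C2′. It is unravelled by a retro-acyloin shift (break ring bond C1–C2, join C2 to C2′) to a 2-hydroxy-2-methylcyclohept-4-enone, whose carbinol carbon is the later C2′ and whose ketone carbon is the later C1.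
3. The seven-membered ketol is cut at its alkene (ring-closing metathesis), at the ketone (Weinreb amide + Grignard) and at the carbinol–allyl bond (enolate allylation of the lactic acid/pivalaldehyde acetal).
4. Forward: acyclic ketol, cycloheptenone (metathesis), cyclohexene (ring contraction), enol triflate, bromochloride, coupling with the separately made side-chain iodide (four steps), desilylation. The C2′ oxygen needed for the shift leaves as triflate in the coupling.
5. Stereochemistry: C1 from (S)-lactic acid (self-regeneration of the stereocentre, then chirality transfer in the 1,2-shift); C3 and C4 from C1 (hydroxyl-delivered chloride, anti bromine); C5′ from a chiral acetate aldol with methacrolein.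

Key step: step 6

Assumption: the Lewis-acid-mediated acyloin shift is taken to run through the five-membered chelate with carbinol oxygen and carbonyl oxygen syn; the configurations given for 10 and 11 follow from that geometry.

**Step 1**
Reactants: 1 (S)-lactic acid; 2 pivalaldehyde
Product: 3 (2S,5S)-2-tert-butyl-5-methyl-1,3-dioxolan-4-one
Conditions: cat. p-TsOH, cat. H2SO4, pentane, reflux (water separator); crystallisation from pentane/Et2O, −78 °C
Reagents that add atoms: none
Why: Acid-catalysed acetalisation of the α-hydroxy acid; the cis acetal is expected to predominate and to be purified by crystallisation, so the lactic acid stereocentre is copied into the acetal carbon C2.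

**Step 2**
Reactants: 3
Product: 5 (2S,5R)-2-tert-butyl-5-methyl-5-(prop-2-en-1-yl)-1,3-dioxolan-4-one, via lithium enolate 4 (not isolated)
Conditions: LiN(iPr)2, THF, −78 °C; allyl bromide, −78 → −30 °C
Reagents that add atoms: allyl bromide, C=CCBr
Why: Enolate alkylation with self-regeneration of the stereocentre: the planar enolate is attacked anti to the tert-butyl group, so the allyl group takes the place of the former hydrogen and C5 is rebuilt as a quaternary carbinol carbon of defined configuration (5R).

**Step 3**
Reactants: 5
Product: 6 (2R)-2-hydroxy-N-methoxy-N,2-dimethylpent-4-enamide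
Conditions: MeNH(OMe)·HCl, AlMe3, CH2Cl2, 0 → 25 °C; aq. Rochelle salt
Reagents that add atoms: N,O-dimethylhydroxylamine hydrochloride, CNOC.Cl
Why: Aluminium amide aminolysis of the acylal-type lactone opens the dioxolanone, releases the pivalaldehyde auxiliary and gives the Weinreb amide without touching the quaternary carbinol.

**Step 4**
Reactants: 6 (2R)-2-hydroxy-N-methoxy-N,2-dimethylpent-4-enamide; 7 4-bromo-2-methylbut-1-ene
Product: 9 (4R)-4-hydroxy-4,8-dimethylnona-1,8-dien-5-one, via Grignard reagent 8 (not isolated)
Conditions: Mg, THF (7 → 8); then 6 (2.5 equiv of 8), THF, 0 °C; aq. NH4Cl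
Reagents that add atoms: none
Why: Grignard addition to a Weinreb amide stops at the ketone because the chelated tetrahedral intermediate survives until work-up; one equivalent of reagent is spent on the free hydroxyl.

**Step 5**
Reactants: 9
Product: 10 (2R)-2-hydroxy-2,5-dimethylcyclohept-4-en-1-one
Conditions: second-generation Grubbs catalyst (H2IMes)(PCy3)Cl2Ru=CHPh (5 mol %), CH2Cl2 (5 mM), 40 °C
Reagents that add atoms: none
Why: Ring-closing metathesis between the allyl group and the 1,1-disubstituted alkene forms the trisubstituted C4=C5 alkene of the seven-membered ring; only these two alkenes are present, so no other ring can form.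

**Step 6**
Reactants: 10
Product: 11 1-[(1S)-1-hydroxy-4-methylcyclohex-3-en-1-yl]ethan-1-one
Conditions: Al(OtBu)3 (30 mol %), toluene, 90 °C
Reagents that add atoms: none
Why: The aluminium alkoxide of 10 holds the carbinol oxygen and the ketone oxygen in a five-membered chelate, the ring bond C2–C3 then stands nearly perpendicular to the carbonyl plane, and the allylic carbon C3 migrates with its electron pair from C2 to C1 while C2 becomes the acetyl carbonyl; this is the α-ketol (acyloin) rearrangement in its ring-contracting sense, the reverse of the familiar expansion of 1-acylcycloalkanols. The cyclohexene ring is closed by this suprafacial 1,2-shift and not by a cyclisation of a chain. The only new stereocentre, C1, is set by chirality transfer: in the chelate the migrating carbon already lies over one face of the carbonyl and is delivered to that face, so (2R)-10 should give (1S)-11 while the old stereocentre is erased. The step needs ring-bond migration to win over methyl migration and the chelated over the open transition state; the better migratory aptitude and alignment of the allylic ring carbon, the release of medium-ring strain, and a chelating aluminium alkoxide that has no transferable hydride should secure both. A methyl shift followed by contraction through the other ring bond would give the same constitution and, through the same chelate, the same enantiomer, so the material should funnel to 11 under thermodynamic control.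

**Step 7**
Reactants: 11
Product: 13 1-[(1S)-1-hydroxy-4-methylcyclohex-3-en-1-yl]ethenyl trifluoromethanesulfonate, via dipotassium alkoxide enolate 12 (not isolated)
Conditions: KN(SiMe3)2 (2.2 equiv), THF, −78 °C; N-(5-chloropyridin-2-yl)bis(trifluoromethanesulfonyl)imide (1.1 equiv), −78 → −30 °C; aq. NH4Cl
Reagents that add atoms: N-(5-chloropyridin-2-yl)bis(trifluoromethanesulfonyl)imide, FC(F)(F)S(=O)(=O)N(c1ccc(Cl)cn1)S(=O)(=O)C(F)(F)F
Why: Kinetic deprotonation at the only enolisable position (the acetyl methyl) and O-sulfonylation of the enolate give the enol triflate, the hindered tertiary alkoxide being expected to react more slowly; the electron-poor alkene masks C2′ during the halogenation and is the later coupling handle.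

**Step 8**
Reactants: 13
Product: 15 1-[(1S,3S,4S)-4-bromo-3-chloro-1-hydroxy-4-methylcyclohexyl]ethenyl trifluoromethanesulfonate, via chlorotitanium alkoxide 14 (not isolated)
Conditions: ClTi(OiPr)3 (1.2 equiv), hexanes/CH2Cl2, 25 °C; then NBS (1.1 equiv), −20 °C
Reagents that add atoms: N-bromosuccinimide, O=C1CCC(=O)N1Br; chlorotitanium triisopropoxide, CC(C)O[Ti](Cl)(OC(C)C)OC(C)C
Why: Proposed new method: the tertiary alkoxide of 13 exchanges onto titanium, NBS forms the bromonium ion reversibly on either face of the trisubstituted alkene, and only the bromonium ion anti to the titanium alkoxide can be opened intramolecularly by the titanium-bound chloride, which reaches C3 (not C4) through a six-membered chair-like array with the alkoxide axial; the trans-diaxial opening should place Cl on the secondary carbon syn to the oxygen (3S) and leave Br on the tertiary carbon anti to it (4S), against the Markovnikov preference, and the enol triflate alkene is too electron-poor to compete; the closest known reaction type is the titanium-alkoxide-directed bromochlorination of allylic alcohols, where chloride is delivered to the alkene carbon nearer the oxygen through a five-membered array, here extended to a cyclic tertiary homoallylic alcohol.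

**Step 9**
Reactants: 16 (1R)-2-hydroxy-1,2,2-triphenylethyl acetate; 17 methacrolein
Product: 19 (1R)-2-hydroxy-1,2,2-triphenylethyl (3R)-3-hydroxy-4-methylpent-4-enoate, via dilithium alkoxide enolate 18 (not isolated)
Conditions: LiN(iPr)2 (2.2 equiv), THF, −78 → 0 °C; then 17, THF/2-methylbutane, −110 °C; aq. NH4Cl; recrystallisation
Reagents that add atoms: none
Why: Acetate aldol 1,2-addition of the doubly deprotonated chiral acetate to the enal; the triphenylglycol ester controls the facial selectivity, the (R)-reagent being known to give (R)-β-hydroxy esters with α-branched aldehydes, and crystallisation should upgrade the adduct.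

**Step 10**
Reactants: 19
Product: 20 (3R)-4-methylpent-4-ene-1,3-diol
Conditions: LiAlH4, THF, 0 → 25 °C
Reagents that add atoms: none
Why: Hydride reduction of the ester releases the diol and the recoverable triphenylethanediol auxiliary; the isolated alkene and the carbinol stereocentre are not touched.

**Step 11**
Reactants: 20
Product: 21 (3R)-5-iodo-2-methylpent-1-en-3-ol
Conditions: I2, PPh3, imidazole, CH2Cl2, 0 °C
Reagents that add atoms: iodine, II
Why: Appel-type iodination is selective for the primary over the more hindered secondary allylic hydroxyl.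

**Step 12**
Reactants: 21
Product: 22 triethyl{[(3R)-5-iodo-2-methylpent-1-en-3-yl]oxy}silane
Conditions: Et3SiCl, imidazole, CH2Cl2, 0 °C
Reagents that add atoms: chlorotriethylsilane, CC[Si](Cl)(CC)CC
Why: Silylation of the secondary alcohol; the triethylsilyl ether is stable to zinc insertion and cross-coupling and is removable under mild buffered conditions at the end.

**Step 13**
Reactants: 15 1-[(1S,3S,4S)-4-bromo-3-chloro-1-hydroxy-4-methylcyclohexyl]ethenyl trifluoromethanesulfonate; 22 triethyl{[(3R)-5-iodo-2-methylpent-1-en-3-yl]oxy}silane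
Product: 24 (1S,3S,4S)-4-bromo-3-chloro-4-methyl-1-{(5R)-6-methyl-5-[(triethylsilyl)oxy]hepta-1,6-dien-2-yl}cyclohexan-1-ol, via alkylzinc iodide 23 (not isolated)
Conditions: Zn dust, LiCl, THF, 25 °C (22 → 23, solution separated from excess Zn); then 15, 23 (1.5 equiv), Pd(OAc)2 (5 mol %), SPhos (10 mol %), THF, 25 °C
Reagents that add atoms: none
Why: Negishi sp2–sp3 cross-coupling of the enol triflate with the primary alkylzinc under conditions of a type that tolerates free hydroxyl groups; the tertiary C–Br and secondary C–Cl bonds are poor partners for oxidative addition at room temperature, no metallic zinc enters the coupling flask, and no stereocentre is formed or touched.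

**Step 14**
Reactants: 24
Product: 25 (1S,3S,4S)-4-bromo-3-chloro-1-[(5R)-5-hydroxy-6-methylhepta-1,6-dien-2-yl]-4-methylcyclohexan-1-ol
Conditions: HF·pyridine, pyridine, THF, 0 °C
Reagents that add atoms: none
Why: Buffered fluoride cleavage of the triethylsilyl ether; the vicinal chlorine retards ionisation of the tertiary bromide, and no base is present that could cause elimination or transannular ether formation from the C1 alkoxide.

**Compound list**

1 | (S)-lactic acid | C[C@H](O)C(=O)O | starting material
2 | pivalaldehyde | CC(C)(C)C=O | starting material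
3 | (2S,5S)-2-tert-butyl-5-methyl-1,3-dioxolan-4-one | C[C@@H]1O[C@H](C(C)(C)C)OC1=O | intermediate
4 | lithium enolate of 3 (lithium (2S)-2-tert-butyl-5-methyl-1,3-dioxol-4-olate) | CC1=C(O[Li])O[C@@H](C(C)(C)C)O1 | intermediate (not isolated)
5 | (2S,5R)-2-tert-butyl-5-methyl-5-(prop-2-en-1-yl)-1,3-dioxolan-4-one | C[C@]1(CC=C)O[C@H](C(C)(C)C)OC1=O | intermediate
6 | (2R)-2-hydroxy-N-methoxy-N,2-dimethylpent-4-enamide | C=CC[C@@](C)(O)C(=O)N(C)OC | intermediate
7 | 4-bromo-2-methylbut-1-ene | C=C(C)CCBr | starting material
8 | (3-methylbut-3-en-1-yl)magnesium bromide | C=C(C)CC[Mg]Br | intermediate (not isolated)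
9 | (4R)-4-hydroxy-4,8-dimethylnona-1,8-dien-5-one | C=CC[C@@](C)(O)C(=O)CCC(C)=C | intermediate
10 | (2R)-2-hydroxy-2,5-dimethylcyclohept-4-en-1-one | CC1=CC[C@@](C)(O)C(=O)CC1 | intermediate
11 | 1-[(1S)-1-hydroxy-4-methylcyclohex-3-en-1-yl]ethan-1-one | CC(=O)[C@]1(O)CCC(C)=CC1 | intermediate
12 | dipotassium alkoxide enolate of 11 | C=C(O[K])[C@]1(O[K])CCC(C)=CC1 | intermediate (not isolated)
13 | 1-[(1S)-1-hydroxy-4-methylcyclohex-3-en-1-yl]ethenyl trifluoromethanesulfonate | C=C(OS(=O)(=O)C(F)(F)F)[C@]1(O)CCC(C)=CC1 | intermediate
14 | chlorobis(propan-2-olato)titanium alkoxide of 13 | C=C(OS(=O)(=O)C(F)(F)F)[C@]1(O[Ti](Cl)(OC(C)C)OC(C)C)CCC(C)=CC1 | intermediate (not isolated)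
15 | 1-[(1S,3S,4S)-4-bromo-3-chloro-1-hydroxy-4-methylcyclohexyl]ethenyl trifluoromethanesulfonate | C=C(OS(=O)(=O)C(F)(F)F)[C@]1(O)CC[C@](C)(Br)[C@@H](Cl)C1 | intermediate
16 | (1R)-2-hydroxy-1,2,2-triphenylethyl acetate | CC(=O)O[C@H](c1ccccc1)C(O)(c1ccccc1)c1ccccc1 | starting material
17 | methacrolein | CC(=C)C=O | starting material
18 | dilithium alkoxide enolate of 16 | C=C(O[Li])O[C@H](c1ccccc1)C(O[Li])(c1ccccc1)c1ccccc1 | intermediate (not isolated)
19 | (1R)-2-hydroxy-1,2,2-triphenylethyl (3R)-3-hydroxy-4-methylpent-4-enoate | CC(=C)[C@H](O)CC(=O)O[C@H](c1ccccc1)C(O)(c1ccccc1)c1ccccc1 | intermediate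
20 | (3R)-4-methylpent-4-ene-1,3-diol | CC(=C)[C@H](O)CCO | intermediate
21 | (3R)-5-iodo-2-methylpent-1-en-3-ol | CC(=C)[C@H](O)CCI | intermediate
22 | triethyl{[(3R)-5-iodo-2-methylpent-1-en-3-yl]oxy}silane | CC(=C)[C@H](O[Si](CC)(CC)CC)CCI | intermediate
23 | {(3R)-4-methyl-3-[(triethylsilyl)oxy]pent-4-en-1-yl}zinc iodide | CC(=C)[C@H](O[Si](CC)(CC)CC)CC[Zn]I | intermediate (not isolated)
24 | (1S,3S,4S)-4-bromo-3-chloro-4-methyl-1-{(5R)-6-methyl-5-[(triethylsilyl)oxy]hepta-1,6-dien-2-yl}cyclohexan-1-ol | C=C(C)[C@H](O[Si](CC)(CC)CC)CCC(=C)[C@]1(O)CC[C@](C)(Br)[C@@H](Cl)C1 | intermediate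
25 | (1S,3S,4S)-4-bromo-3-chloro-1-[(5R)-5-hydroxy-6-methylhepta-1,6-dien-2-yl]-4-methylcyclohexan-1-ol | C=C(C)[C@H](O)CCC(=C)[C@]1(O)CC[C@](C)(Br)[C@@H](Cl)C1 | target

**Count and risks**

Total step count: 14. Longest linear sequence: 10 steps (steps 1–8, 13, 14); the side-chain iodide takes 4 steps (9–12).

**Step 8 (most likely to fail).** Chloride may arrive from a second titanium centre at the tertiary carbon (Markovnikov regiochemistry), or the titanium-bound oxygen may attack C4 across the ring (transannular bromoetherification). The fallback sets out from 13 and comes back at 15, using known reactions in which electronic and trans-diaxial demands point the same way at each stage. NBS in aqueous acetone should give the bromohydrin 1-[(1S,3S,4S)-3-bromo-1,4-dihydroxy-4-methylcyclohexyl]ethenyl trifluoromethanesulfonate F1 (bromonium ion on the hydroxyl face, water at the tertiary carbon). DBU in CH2Cl2 closes it to the epoxide 1-[(1R,3S,6S)-3-hydroxy-6-methyl-7-oxabicyclo[4.1.0]heptan-3-yl]ethenyl trifluoromethanesulfonate F2, anti to the C1 hydroxyl. Li2CuCl4 in THF opens F2 at the secondary carbon with inversion to the chlorohydrin 1-[(1S,3S,4S)-3-chloro-1,4-dihydroxy-4-methylcyclohexyl]ethenyl trifluoromethanesulfonate F3. Anhydrous HBr in CH2Cl2 at −20 °C then replaces the tertiary hydroxyl by bromide with retention: bromide enters axially and anti to the vicinal chlorine, while the C1 hydroxyl is deactivated toward ionisation by the neighbouring enol triflate. This gives 15.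

**Step 6.** Part of the material may pass through a non-chelated transition state (loss of enantiomeric purity), or the cycloheptenone may undergo Lewis-acid-induced transannular reactions before the shift. The fallback reaches 11 without a change of ring size; it sets out from pivalaldehyde 2 and comes back at 11. Purchased (R)-lactic acid F4 and 2 give, as in step 1, (2R,5R)-2-tert-butyl-5-methyl-1,3-dioxolan-4-one F5. Radical bromination (NBS, AIBN, cyclohexane, reflux) gives 5-bromo-2-tert-butyl-5-methyl-1,3-dioxolan-4-one F6 (acetal carbon unchanged in space, 2S by the sequence rule). Et3N then eliminates HBr to give (2R)-2-tert-butyl-5-methylidene-1,3-dioxolan-4-one F7. Its thermal Diels–Alder reaction with isoprene (toluene, sealed tube) should occur anti to the tert-butyl group and mainly in the para sense, giving (2R,5S)-2-tert-butyl-8-methyl-1,3-dioxaspiro[4.5]dec-7-en-4-one F8; the meta isomer is removed by chromatography. AlMe3/MeNH(OMe)·HCl opens F8 to (1S)-1-hydroxy-N-methoxy-N,4-dimethylcyclohex-3-ene-1-carboxamide F9, and MeMgBr (excess, THF, 0 °C) converts F9 into 11.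

**Step 13.** The vicinal bromine and chlorine may be lost by reductive anti-elimination (zerovalent palladium, iodide or the organozinc), or the organozinc may be protonated by the free hydroxyl. The fallback couples before any halogen is present and brings the halogens in through an epoxide; it sets out from 13 and comes back at 24. Hydroxyl-directed epoxidation (VO(acac)2 cat., t-BuOOH, CH2Cl2) gives the syn epoxide 1-[(1S,3S,6R)-3-hydroxy-6-methyl-7-oxabicyclo[4.1.0]heptan-3-yl]ethenyl trifluoromethanesulfonate F10. F10 is coupled with 23 under the conditions of step 13 to (1S,3S,6R)-6-methyl-3-{(5R)-6-methyl-5-[(triethylsilyl)oxy]hepta-1,6-dien-2-yl}-7-oxabicyclo[4.1.0]heptan-3-ol F11. MgBr2·OEt2 in Et2O at −20 °C opens the epoxide at the tertiary carbon with inversion (Markovnikov and trans-diaxial demands coincide) to the bromohydrin (1S,3S,4S)-4-bromo-4-methyl-1-{(5R)-6-methyl-5-[(triethylsilyl)oxy]hepta-1,6-dien-2-yl}cyclohexane-1,3-diol F12. PPh3/CCl4 then converts the secondary hydroxyl into the chloride with retention, through the bromonium ion formed by participation of the anti bromine and its trans-diaxial opening at the secondary carbon. This gives 24.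

**Further compounds**

F1 | step 8 | 1-[(1S,3S,4S)-3-bromo-1,4-dihydroxy-4-methylcyclohexyl]ethenyl trifluoromethanesulfonate | C=C(OS(=O)(=O)C(F)(F)F)[C@]1(O)CC[C@](C)(O)[C@@H](Br)C1
F2 | step 8 | 1-[(1R,3S,6S)-3-hydroxy-6-methyl-7-oxabicyclo[4.1.0]heptan-3-yl]ethenyl trifluoromethanesulfonate | C=C(OS(=O)(=O)C(F)(F)F)[C@]1(O)CC[C@]2(C)O[C@@H]2C1
F3 | step 8 | 1-[(1S,3S,4S)-3-chloro-1,4-dihydroxy-4-methylcyclohexyl]ethenyl trifluoromethanesulfonate | C=C(OS(=O)(=O)C(F)(F)F)[C@]1(O)CC[C@](C)(O)[C@@H](Cl)C1
F4 | step 6 | (R)-lactic acid (purchased antipode of 1) | C[C@@H](O)C(=O)O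
F5 | step 6 | (2R,5R)-2-tert-butyl-5-methyl-1,3-dioxolan-4-one | C[C@H]1O[C@@H](C(C)(C)C)OC1=O
F6 | step 6 | (2S)-5-bromo-2-tert-butyl-5-methyl-1,3-dioxolan-4-one (C5 not defined) | CC1(Br)O[C@@H](C(C)(C)C)OC1=O
F7 | step 6 | (2R)-2-tert-butyl-5-methylidene-1,3-dioxolan-4-one | C=C1O[C@@H](C(C)(C)C)OC1=O
F8 | step 6 | (2R,5S)-2-tert-butyl-8-methyl-1,3-dioxaspiro[4.5]dec-7-en-4-one | CC1=CC[C@]2(CC1)O[C@@H](C(C)(C)C)OC2=O
F9 | step 6 | (1S)-1-hydroxy-N-methoxy-N,4-dimethylcyclohex-3-ene-1-carboxamide | CON(C)C(=O)[C@]1(O)CCC(C)=CC1
F10 | step 13 | 1-[(1S,3S,6R)-3-hydroxy-6-methyl-7-oxabicyclo[4.1.0]heptan-3-yl]ethenyl trifluoromethanesulfonate | C=C(OS(=O)(=O)C(F)(F)F)[C@]1(O)CC[C@@]2(C)O[C@H]2C1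
F11 | step 13 | (1S,3S,6R)-6-methyl-3-{(5R)-6-methyl-5-[(triethylsilyl)oxy]hepta-1,6-dien-2-yl}-7-oxabicyclo[4.1.0]heptan-3-ol | C=C(C)[C@H](O[Si](CC)(CC)CC)CCC(=C)[C@]1(O)CC[C@@]2(C)O[C@H]2C1
F12 | step 13 | (1S,3S,4S)-4-bromo-4-methyl-1-{(5R)-6-methyl-5-[(triethylsilyl)oxy]hepta-1,6-dien-2-yl}cyclohexane-1,3-diol | C=C(C)[C@H](O[Si](CC)(CC)CC)CCC(=C)[C@]1(O)CC[C@](C)(Br)[C@@H](O)C1
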